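**Retrosynthetic overview**
1. Target 7 ⇐ 5 by cleavage of the two aryl methyl ethers.
2. 5 ⇐ 3 by the key C–O bond formation: ketone-directed double ortho-C–H oxygenation installs both 2'-oxygens on the finished cyclobutane.
3. 3 (all-trans) ⇐ 2 (syn head-to-tail photodimer) by a new thermodynamic stereo-editing step that inverts one benzylic and one α-keto centre.
4. 2 ⇐ two molecules of commercial 1 by host-templated solid-state [2+2] photodimerisation; the cyclobutane is the only ring formed (step 1).

Assumption: the SMILES describes the all-trans (1α,2β,3α,4β) isomer, which has two mirror planes and is achiral, so the "single enantiomer" is this one meso diastereomer and only relative configuration has to be controlled.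

**Step 1**
Reactants: 1 (E)-4'-methoxychalcone (two molecules)
Product: 2 (1α,2α,3β,4β)-1,3-bis(4-methoxybenzoyl)-2,4-diphenylcyclobutane (syn head-to-tail dimer; r-1,c-2,t-3,t-4; achiral)
Conditions: co-crystallise 1 with 1,1,6,6-tetraphenylhexa-2,4-diyne-1,6-diol (0.5 equiv) from Et2O/hexane; irradiate the powder, 400 W high-pressure Hg lamp, Pyrex, rt, 8 h; SiO2 (host recovered)
Reagents that add atoms: none
Why: Topochemical [2+2] photocycloaddition in a host–guest inclusion crystal, where the diol host hydrogen-bonds two carbonyl guests into an antiparallel, inversion-related pair with parallel C=C bonds about 4 Å apart, so suprafacial closure gives only the head-to-tail r-1,c-2,t-3,t-4 dimer, as established for the parent chalcone.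

**Step 2**
Reactants: 2 (1α,2α,3β,4β)-1,3-bis(4-methoxybenzoyl)-2,4-diphenylcyclobutane
Product: 3 (1α,2β,3α,4β)-1,3-bis(4-methoxybenzoyl)-2,4-diphenylcyclobutane (all-trans)
Conditions: 4CzIPN (2 mol%), iPr3SiSH (20 mol%), DBU (50 mol%), MeCN/PhCF3 1:1 (0.05 M), 456 nm LEDs, 35 °C, Ar, 36 h
Reagents that add atoms: none
Why: Proposed new method: the photo-oxidised silanethiolate gives an electrophilic thiyl radical whose S–H bond (about 87 kcal/mol) matches the tertiary benzylic C2/C4–H bonds (about 86 kcal/mol), so hydrogen-atom abstraction and return from either face are reversible and epimerise the phenyl-bearing carbons, while free DBU epimerises the aroyl-bearing C1/C3 by enolisation; because both processes are reversible and the all-trans isomer (no cis-vicinal contacts, all four groups pseudo-equatorial) is the global minimum, every head-to-tail diastereomer drains into 3, which sets all four stereocentres, with ring-opening of the cyclobutyl radical expected to be much slower than hydrogen return; the closest known reaction types are photocatalytic hydrogen-atom-transfer epimerisation (stereochemical editing) of tertiary C–H stereocentres, thiyl-radical racemisation of benzylic amines, and base epimerisation α to ketones.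

**Step 3**
Reactants: 3 (1α,2β,3α,4β)-1,3-bis(4-methoxybenzoyl)-2,4-diphenylcyclobutane
Product: 5 (1α,2β,3α,4β)-1,3-bis(2-hydroxy-4-methoxybenzoyl)-2,4-diphenylcyclobutane, via bis(aryl trifluoroacetate) 4 (not isolated)
Conditions: [RuCl2(p-cymene)]2 (5 mol%), K2S2O8 (4.4 equiv), CF3CO2H/(CF3CO)2O 4:1, 80 °C, 16 h; then NaHCO3, MeOH/H2O, rt
Reagents that add atoms: trifluoroacetic acid, OC(=O)C(F)(F)F (its oxygen becomes the phenolic oxygen)
Why: Ketone-directed C–H oxygenation in which the weakly coordinating carbonyl guides carboxylate-assisted ortho-metalation at the Ru(O2CCF3)2(p-cymene) species formed from [RuCl2(p-cymene)]2, persulfate oxidises the five-membered ruthenacycle and C–O reductive elimination gives the aryl trifluoroacetate, which is hydrolysed on work-up; only the anisoyl rings can form this metallacycle, and the all-trans ring is already the thermodynamic arrangement, so acid cannot change it.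

**Step 4**
Reactants: 5 (1α,2β,3α,4β)-1,3-bis(2-hydroxy-4-methoxybenzoyl)-2,4-diphenylcyclobutane
Product: 7 (1α,2β,3α,4β)-1,3-bis(2,4-dihydroxybenzoyl)-2,4-diphenylcyclobutane (target CNP0398987.1), via tetrakis(dibromoboryl) aryl ether 6 (not isolated)
Conditions: BBr3 (8 equiv), CH2Cl2, −78 °C → rt, 6 h; then MeOH, H2O, 0 °C
Reagents that add atoms: none
Why: Lewis-acid cleavage of aryl methyl ethers, in which bromide attacks the O-methyl carbon of the boron-complexed ether and the aryloxyboranes are hydrolysed on work-up, with no stereocentre involved.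

**Compound list**
1 | (E)-4'-methoxychalcone, (E)-1-(4-methoxyphenyl)-3-phenylprop-2-en-1-one (commercial) | COc1ccc(cc1)C(=O)/C=C/c1ccccc1 | starting material
2 | (1α,2α,3β,4β)-1,3-bis(4-methoxybenzoyl)-2,4-diphenylcyclobutane (syn head-to-tail dimer, achiral) | O=C(c1ccc(OC)cc1)[C@@H]1[C@H](c2ccccc2)[C@@H](C(=O)c2ccc(OC)cc2)[C@H]1c1ccccc1 | intermediate
3 | (1α,2β,3α,4β)-1,3-bis(4-methoxybenzoyl)-2,4-diphenylcyclobutane (all-trans, achiral) | O=C(c1ccc(OC)cc1)[C@H]1[C@H](c2ccccc2)[C@@H](C(=O)c2ccc(OC)cc2)[C@@H]1c1ccccc1 | intermediate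
4 | (1α,2β,3α,4β)-1,3-bis[4-methoxy-2-(trifluoroacetoxy)benzoyl]-2,4-diphenylcyclobutane | O=C(c1ccc(OC)cc1OC(=O)C(F)(F)F)[C@H]1[C@H](c2ccccc2)[C@@H](C(=O)c2ccc(OC)cc2OC(=O)C(F)(F)F)[C@@H]1c1ccccc1 | intermediate
5 | (1α,2β,3α,4β)-1,3-bis(2-hydroxy-4-methoxybenzoyl)-2,4-diphenylcyclobutane | O=C(c1ccc(OC)cc1O)[C@H]1[C@H](c2ccccc2)[C@@H](C(=O)c2ccc(OC)cc2O)[C@@H]1c1ccccc1 | intermediate
6 | (1α,2β,3α,4β)-1,3-bis[2,4-bis(dibromoboryloxy)benzoyl]-2,4-diphenylcyclobutane | O=C(c1ccc(OB(Br)Br)cc1OB(Br)Br)[C@H]1[C@H](c2ccccc2)[C@@H](C(=O)c2ccc(OB(Br)Br)cc2OB(Br)Br)[C@@H]1c1ccccc1 | intermediate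
7 | (1α,2β,3α,4β)-1,3-bis(2,4-dihydroxybenzoyl)-2,4-diphenylcyclobutane | O=C(c1ccc(O)cc1O)[C@H]1[C@H](c2ccccc2)[C@@H](C(=O)c2ccc(O)cc2O)[C@@H]1c1ccccc1 | target

Total step count: 4
Longest linear sequence: 4

**Steps most likely to fail**

Step 1 (photodimerisation). The 4'-methoxy guest may not form a 2:1 inclusion crystal, or may pack with the double bonds too far apart. The fallback leaves topochemical control and uses electronic control in solution. It sets out from 1: 1 is irradiated as its BF3 complex (BF3·OEt2 0.5 equiv, CH2Cl2, 0.5 M, 420 nm, −20 °C). Lewis-acid-complexed cinnamoyl chromophores are known to react through a stacked excited complex with a free ground-state partner, which favours the head-to-tail orientation. Head-to-head dimers are removed on silica, and the fallback comes back to the route at 2. It makes no new compound (F0).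

Step 2 (the proposed stereo-editing). The benzylic cyclobutyl radical may ring-open, thiyl abstraction may be too slow, or DBU may open the ring by retro-Michael cleavage. The fallback builds the cis-diphenyl relationship by a stereospecific sequence of known reactions; it sets out from 1 and comes back at 3.
- Benzaldehyde and 2-amino-1-(4-methoxyphenyl)ethanone hydrochloride (Et3N, MgSO4, CH2Cl2) give the imine (E)-N-benzylidene-2-amino-1-(4-methoxyphenyl)ethanone F1.
- Its copper-bound azomethine ylide ([Cu(MeCN)4]PF6, bisphosphine ligand, Et3N, THF) adds to 1 in an exo-selective (3+2) cycloaddition. This gives the racemic 2,5-cis pyrrolidine 3,5-bis(4-methoxybenzoyl)-2,4-diphenylpyrrolidine F2 with the two phenyl groups cis; the endo isomer is removed by chromatography.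
- Nitrogen deletion of F2 with PhI(OH)OTs and ammonium carbamate in CF3CH2OH at 80 °C proceeds through the 1,1-diazene, loss of N2 and stereoretentive collapse of the 1,4-biradical. It gives the cyclobutane (1α,2α,3β,4α)-1,3-bis(4-methoxybenzoyl)-2,4-diphenylcyclobutane F3.
- Catalytic DBU (MeCN, rt) then epimerises the one aroyl-bearing carbon that is cis to both phenyls and delivers 3.

Step 3 (C–H oxygenation). Oxygenation ortho to the methoxy group, persulfate oxidation of the benzylic ring C–H bonds, or incomplete reaction of the second ring may compete. The fallback replaces the weak ketone director by a covalently installed nitrogen director and acetoxylation; it sets out from 3 and comes back at 5.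
- 3 is converted (MeONH2·HCl, pyridine, EtOH, 80 °C) into the bis(O-methyl oxime) of 3, F4.
- Pd(OAc)2 (5 mol%) and PhI(OAc)2 in AcOH/Ac2O at 100 °C give the bis(ortho-acetoxy) bis(O-methyl oxime) F5.
- 6 M HCl in dioxane at 90 °C cleaves both oxime ethers and both acetates to give 5.

**Further compounds**
F0 | step 1 | none | none
F1 | step 2 | (E)-N-benzylidene-2-amino-1-(4-methoxyphenyl)ethanone | COc1ccc(cc1)C(=O)C/N=C/c1ccccc1
F2 | step 2 | rac-3,5-bis(4-methoxybenzoyl)-2,4-diphenylpyrrolidine (2,5-cis; 2,4-cis-diphenyl; 3-aroyl trans to both phenyls; one enantiomer drawn) | N1[C@H](c2ccccc2)[C@@H](C(=O)c2ccc(OC)cc2)[C@H](c2ccccc2)[C@@H]1C(=O)c1ccc(OC)cc1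
F3 | step 2 | (1α,2α,3β,4α)-1,3-bis(4-methoxybenzoyl)-2,4-diphenylcyclobutane | O=C(c1ccc(OC)cc1)[C@@H]1[C@H](c2ccccc2)[C@@H](C(=O)c2ccc(OC)cc2)[C@@H]1c1ccccc1
F4 | step 3 | (1α,2β,3α,4β)-1,3-bis[(methoxyimino)(4-methoxyphenyl)methyl]-2,4-diphenylcyclobutane (oxime geometry not specified) | CON=C(c1ccc(OC)cc1)[C@H]1[C@H](c2ccccc2)[C@@H](C(=NOC)c2ccc(OC)cc2)[C@@H]1c1ccccc1
F5 | step 3 | (1α,2β,3α,4β)-1,3-bis[(2-acetoxy-4-methoxyphenyl)(methoxyimino)methyl]-2,4-diphenylcyclobutane (oxime geometry not specified) | CON=C(c1ccc(OC)cc1OC(C)=O)[C@H]1[C@H](c2ccccc2)[C@@H](C(=NOC)c2ccc(OC)cc2OC(C)=O)[C@@H]1c1ccccc1
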